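To whoever takes the bench: Monday's and Wednesday's flasks share one recipe and differ in stopping time. Free monomer enters over 30 h and passes into chains.

| flask | free monomer | initiator | remark | time |
|---|---|---|---|---|
| oak | 0.15 M (fed, over 30 h) | 2 mM | run made earlier |  |
| Monday's | 0.10 M (fed, over 30 h) | 2.0 mM |  | 5.0 d |
| Wednesday's | 0.10 M (fed, over 30 h) | 2.0 mM |  | 1.5 d |

- oak (time / h: monomer in chains / %): 3.00: 0.3; 4.00: 0.4; 6.00: 2.4; 10.0: 6.3; 15.0: 12.8; 25.0: 32.2; 40.0: 61.7

(each reading ± 0.5 percentage points)

- the average divides the monomer in chains by the number of chains, living and dead together; two radicals that join make one chain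
- the earlier runs do not show the number of chains; that part of a forecast is a guess
- percentages count the whole charge, also what has not yet gone in

- which of the two ends with the longer chains by the average number of monomer units in a chain (living and dead chains, two that joined counted as one) ("neither" if they lie within 10%) (Monday's / Wednesday's / neither)
- average number of monomer units in a chain (living and dead chains, two that joined counted as one) at the end, Monday's
- average number of monomer units in a chain (living and dead chains, two that joined counted as one) at the end, Wednesday's

In the oak run, free monomer at any moment is the share fed so far minus the share in chains. Between 15.0 h and 25.0 h: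

τ = mean free monomer ÷ uptake rate = 22.8 h

This τ is the lifetime of free monomer, the time constant of a pseudo-first-order uptake; it is a reading from the oak run, with the scatter of those readings, taken at 2 mM of initiator, so leave that charge alone. In Monday's and Wednesday's flasks, this reckoning then puts free monomer, as a share of the charge, at:

end of feed: (τ/feed time)(fall of the feed's exponential) = 55.6%
Wednesday's, 0.264 lifetimes later: 42.7%
Monday's, 3.95 lifetimes later: 1.07%

Chains are a guess: taken as growing in step with time, they rise 3.33-fold from Wednesday's stop to Monday's, while monomer in chains rises 1.73-fold. This reckoning puts Wednesday's chains ahead of Monday's by a factor of 1.93.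

The forecast names Wednesday's, with 180 for Monday's and 270 for Wednesday's, a ratio of 1.50, which differs from this reckoning. In its words: “Stopping early favours Wednesday's, because chains keep forming while monomer runs out.”

The flasks give Wednesday's, with 130 for Monday's and 211 for Wednesday's.

    initiator → 2 initiating radical (k = 6.60 × 10⁻⁵ min⁻¹)
    free monomer + initiating radical → growing radical + monomer in chains (k = 1.50 × 10⁵ M⁻¹ s⁻¹)
    free monomer + growing radical → monomer in chains + growing radical, rate k3*[growing radical]*[free monomer] (k = 4.50 × 10⁵ M⁻¹ min⁻¹)
    2 growing radical → dead chain (k = 8.20 × 10⁸ M⁻¹ s⁻¹)

In Wednesday's flask at 0.959 d, the step free monomer + growing radical halves free monomer in 0.68 d, while the breakdown of initiator has a much longer half-life of 7.3 d. Monday's ends with 1.53% free monomer, 62.2% initiator and 7.56 × 10⁻⁴ M dead chain, against the forecast's guess of 0.54 mM chains.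

Wednesday's with 0.40 M of free monomer keeps the initiator and times, so τ again leaves 42.7% of the charge. The computed flask holds 44% of its free monomer at the end, with an average of 842 monomer units in a chain.

(The earlier runs and the new flask were generated by integration for an exercise, noise included.)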